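G comes slowly in these flasks, and that slowness can be measured while solid J stands.

| flask | J | Q | remark | time |
|---|---|---|---|---|
| dusk | 0.40 M | 0.30 M | run made earlier |  |
| noon | 0.40 M | 0.75 M | run made earlier |  |
| spring | 0.40 M | 1.9 M | run made earlier |  |
| midnight | 0.23 M | 0.52 M | run made earlier |  |
| green | 0.40 M | 0.520 M |  | 25 min |
| ochre | 0.40 M | 2.00 M |  | 25 min |
| amber | 0.20 M | 0.520 M |  | 25 min |
| red | 0.10 M | 0.250 M |  | 25 min |

| run | time / min | G / % | J / % |
|---|---|---|---|
| dusk | 1.50 | 0.9 | 71.4 |
| dusk | 4.00 | 2.5 | 49.4 |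
| dusk | 8.00 | 5.2 | 35.7 |
| dusk | 12.0 | 7.7 | 28.2 |
| dusk | 20.0 | 10.6 | 22.3 |
| noon | 4.00 | 6.5 | 47.4 |
| noon | 8.00 | 15.0 | 27.9 |
| noon | 10.0 | 16.8 | 22.5 |
| noon | 15.0 | 21.3 | 10.2 |
| noon | 20.0 | 24.4 | 0 |
| spring | 4.00 | 15.6 | 43.4 |
| spring | 8.00 | 32.7 | 12.5 |
| spring | 10.0 | 39.0 | 2.4 |
| spring | 15.0 | 44.1 | 0.2 |
| spring | 20.0 | 41.5 | 0.3 |
| midnight | 1.50 | 2.6 | 51.4 |
| midnight | 4.00 | 7.4 | 10.6 |
| midnight | 8.00 | 16.8 | 0.5 |
| midnight | 12.0 | 20.1 | 0 |
| midnight | 20.0 | 22.0 | 0 |

(readings scatter by 0.5 percentage points)

- as a solid, counted per litre of solution: J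
- at the start none of J is in solution
- what has only dissolved of J counts as not reacted

1. the flasks by amount of G, in percent of the J charged, highest first, at 25 min (green / ochre / amber / red)
2. the same order at 5.0 min (green / ochre / amber / red)
3. the amount of G, in percent of the J charged of the flask you put first, at 25 min
4. the amount of G, in percent of the J charged of the flask you put last, at 25 min

Take the reading at 4.00 min in each run and divide the molar G formed by molar Q charged and by the time:

- dusk: Q 0.30 M, J left 49.4%, slope 0.00833 /min
- noon: Q 0.75 M, J left 47.4%, slope 0.00867 /min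
- spring: Q 1.9 M, J left 43.4%, slope 0.00821 /min
- midnight: Q 0.52 M, J left 10.6%, slope 0.00818 /min

Down the Q column the charge rises from 0.30 M to 1.9 M, yet the slope column barely moves. The midnight row, with a smaller J charge of 0.23 M, gives a like slope, so at this reading molar G follows Q and the change of loading does not show: the formation looks pseudo-first-order in Q. The mean, 0.00835 /min, is the G slope s: molar G formed per minute per molar Q over the first 4.00 min, with solid present. In percent of the J charged, G is then s times Q times time, divided by the J charge.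

At 5.0 min this reckoning gives ochre 20.9%, amber 10.9%, red 10.4% and green 5.43%. Red's figure is doubtful, because its charge of 0.10 M is less than the 0.112 M that left the midnight solid by 1.50 min, so red's solid may be gone well before 5.0 min. At 25 min the line gives ochre 104%, more than was charged, so the line cannot be carried that far. Spring, the nearest run, reads 44.1% at 15.0 min and 41.5% at 20.0 min.

The forecast, reasoning “While solid remains, G forms” at a slope of about 0.009 per minute, where the reckoning here has s, says ochre > amber > green > red at 25 min and ochre > amber > red > green at 5.0 min, with top 39% and low 14%.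

The flask gives ochre > amber > green > red at 25 min and ochre > amber > red > green at 5.0 min, with top 37.8% and low 14.0%.

    X + Q ⇌ G (K = 1.10 /M, k = 0.0922 /M/min)
    X + Q ⇌ D (K = 64.7 /M, k = 0.00452 /M/min)
    X + G → E (k = 0.0619 /M/min)
    J ⇌ X, rate k4*(cs4 - [X]) while solid is left; crystals form when [X] > cs4 (solubility = 0.250 M, k = 0.390 /min)
    G ⇌ Z (K = 7.56, k = 0.0250 /min)

At 5.0 min red holds 7.42%, below the 10.4% of the line, and stands 1.2 percentage points above green. For ochre at 5.0 min, s gave 20.9% and the flask holds 20.8%. Ochre read at 10 min is reckoned by s at 41.7%, and that flask holds 40.3% of G, with J down to 0.147%.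

The readings were generated by integration with made-up constants; the scatter is artificial.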